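## Structural features

The target is a labdane diterpenoid ester. It is a trans-fused decalin (ring A = C1–C5/C10, ring B = C5–C10; labdane numbering is used for every intermediate) with a gem-dimethyl carbon C4, an angular methyl C20 on the quaternary C10, and an (E)-3-methylpenta-2,4-dienyl chain (C11–C16) on C9. Five stereocentres are present, four of them contiguous (C6–C5–C10–C9) and the fifth, C8, joined to C9: 5α-H, 6α-O (equatorial), 8α-OH with the axial 8β-methyl C17 syn to C20, 9β-chain, 10β-methyl. The 6α-oxygen carries an angelate, a (Z)-2-methylbut-2-enoate that isomerises easily to the tiglate under basic, nucleophilic or acidic activation. The conjugated terminal diene is sensitive to acid, electrophilic oxidants and dienophiles, and the tertiary 8-hydroxyl can dehydrate or add to C12. The real difficulties are two. The all-carbon quaternary C10 lies between the C4 side and the branched C9 and cannot be corrected once made. The C8 carbinol has the configuration opposite to the one that direct methyl addition to an 8-ketone would give. The oxygen atoms on C6 and C8 stand 1,3 across C7, which is an aldol retron inside ring B: a C6 aldehyde and a C8 methyl ketone close ring B at C6–C7. C5 and C9 are then each α to one of the two carbonyls and C6 is reversible by retro-aldol, so only C10 has to be set beforehand.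

## Logic of the disconnections

**28 ⇒ 25 + 26.** The C6–O acyl bond is cut first because the Z-enoate is the most fragile group and would not survive hydride, ylide or fluoride chemistry. This removes the ester from every earlier step. The forward acylation must reach a hindered secondary hydroxyl next to a free tertiary one without Z/E isomerisation. 25 comes from 24 by desilylation.

**24 ⇒ 23 ⇒ 21 + 22.** C14=C15 and then C12=C13 are cut as two carbonyl olefinations. The trisubstituted E-alkene is best set by a stabilised ylide, and the terminal methylene by a C1 ylide on the resulting enal. The side chain shrinks to a two-carbon stub on C9. The forward steps require that the lactol 21 opens, that E-selectivity is high, and that the 8-hydroxyl does not add to C12.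

**21 ⇒ 20 ⇒ 19 ⇒ 18 ⇒ 17.** The C12 oxidation level is adjusted and the C8–C17 bond is cut. The carbinol is traced through the α-epoxide to the exocyclic alkene and then to the 8-ketone, because a methyl nucleophile would attack that ketone from the α-face and give the wrong epimer. The gain is a C8 carbonyl, which is the aldol retron. The forward steps need α-face epoxidation, hydride attack at C17 and a methylenation that does not eliminate the β-oxygen. The reduction of the ester to the C12 alcohol comes in the same hydride step.

**17 ⇒ 16 ⇒ 15.** After removal of the silyl group the C6–C7 bond is cut (aldol). This removes ring B and the three stereocentres C5, C6 and C9 at once and leaves a monocyclic keto-aldehyde whose only fixed centre is C10. The forward step must be reversible, must stop before dehydration, and must enolise only the methyl ketone productively.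

**15 ⇒ 14 ⇒ 12 ⇒ 11.** Both carbonyls of 15 are traced to alcohols so that they can be released together in one oxidation. The C6 alcohol comes from the C5=C6 exocyclic alkene and the C7–C8 bond is cut as a methyl addition to an aldehyde. This removes C7 and masks C6 as an alkene that cannot migrate. The forward steps need addition to the aldehyde in preference to the ester, no lactonisation of the γ-hydroxy ester, and hydroboration of a hindered alkene.

**11 ⇒ 6 + 7.** The C9–C11 bond is cut because C9 is the only acidic carbon of 6 and 7 is a reactive, commercial two-carbon electrophile. The forward alkylation cannot use the free aldehyde enolate and has to go through a metallated imine.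

**6 ⇒ 5 ⇒ 4.** The terminal carbon of the allyl group is cut off (alkene cleavage) and C6 is disconnected from C5 (methylenation). The allyl group thus serves as a latent C9–C8 aldehyde, and the route is back at a compound with a single carbonyl. The forward steps must cleave the monosubstituted alkene only and must olefinate a ketone flanked by two quaternary carbons.

**4 ⇒ 3 ⇒ 1 + 2.** The C9–C10 bond is cut as a catalytic enantioselective allylation. The enol carbonate can form in only one direction and delivers both reaction partners in one molecule. The materials become achiral and commercial. The forward step must give high enantioselectivity, because every later centre is referenced to C10.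

## Other disconnections considered

**Alternative 1:** The cut goes through C5–C10 and C8–C9, so both rings fall to the acyclic trienal A2, (2E,8Z,10E)-3,7,7-trimethyl-9-(triisopropylsilyloxy)dodeca-2,8,10-trienal. In the forward direction A2 would undergo an intramolecular Diels–Alder reaction under a chiral oxazaborolidinium Lewis acid bound to the formyl group. The 2-silyloxydiene C5=C6–C7=C8 would add across the enal C9=C10 to give A1, 6-(triisopropylsilyloxy)drim-6-en-11-al.
- In favour: two rings, two C–C bonds and four stereocentres (C5, C8, C9, C10) arise in one step, which is better than the chosen plan in rings and bonds per step. The absolute configuration comes from a catalyst, as in the chosen plan (equal). C6 already carries oxygen.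
- Against: the dienophile carbon C10 is β,β-disubstituted and the diene terminus C5 is neopentyl, so C5–C10 must form between two crowded carbons. A cationic Lewis acid could instead start a stepwise Mukaiyama–Michael pathway and lose the suprafacial relay.
- Against: A1 has no oxygen at C8. The 8α-hydroxyl would have to be brought in through a C7=C8 enone, epoxidation and reductive opening. The remaining 6-ketone would then have to be reduced to the equatorial alcohol against the preference of hydride for α-attack. The C11 formyl group also needs a one-carbon homologation before the diene can be built.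
- Comparison: on structure the alternative reaches the carbon skeleton faster but misses the 6,8-dioxygen pattern that the aldol delivers directly. On mechanism it is kinetically controlled with no way to correct a wrong centre, whereas the aldol corrects C5, C6 and C9 by equilibration. On step economy, making A2 with three defined double-bond geometries and repairing the oxidation pattern after A1 should cost more than the ring construction saves.

**Alternative 2:** The cut goes through C1–C10 and C4–C5 of ring A. In the forward direction the enal-ester A4, ethyl (2E)-3-methyl-4-oxobut-2-enoate, and the aminosiloxydiene A5, (1E)-3-(tert-butyldimethylsilyloxy)-N,N-dimethylbuta-1,3-dien-1-amine, would combine in an endo-selective Diels–Alder reaction under a chiral salen–chromium chloride catalyst (trivalent chromium). The product would be A3, ethyl 3-(tert-butyldimethylsilyloxy)-5-(dimethylamino)-6-formyl-6-methylcyclohex-3-ene-1-carboxylate.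
- In favour: C10 and C5 are set together in the first C–C bond-forming step from two small achiral components. The trans relation of the C9 and C6 carbons follows from the E geometry of A4. This is better than the chosen plan at C5, which there depends on equilibration, and equal at C10. The C6 and C9 carbons also arrive differentiated as ester and aldehyde.
- Against: ring A of A3 is over-functionalised. The amine at C1 and the silyl enol ether at C3 have to be removed, the C1=C2 alkene saturated and the C4 gem-dimethyl group added by double alkylation, about six steps that build nothing of the target. Ring B is still missing, and C9 is a formyl carbon that needs two further C–C bonds (to C8 and to C11).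
- Comparison: on structure the alternative solves the quaternary centre and C5 elegantly but leaves all of ring B and its three stereocentres open. On mechanism both plans rely on one catalyst-controlled step, but here nothing later can be corrected by equilibration. On step economy the route should be clearly longer than the chosen one.

**Alternative 3:** The cut goes through C9–C10. The precursor A7 is methyl (2E)-4-hydroxy-6-(4-methoxybenzyloxy)-4-methyl-6-(2,6,6-trimethylcyclohex-2-en-1-yl)hex-2-enoate, with C5, C6 and C8 configured as in the product. In the forward direction an iron hydride, formed in situ from a trivalent iron β-diketonate and an arylsilane, would transfer a hydrogen atom to C1 of the ring alkene. The tertiary C10 radical would add 6-exo-trig to the enoate carbon C9 to give A6, methyl 8α-hydroxy-6α-(4-methoxybenzyloxy)-13,14,15,16-tetranorlabdan-12-oate.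
- In favour: A6 already holds the protected 6α-oxygen, the C8 carbinol with its methyl group and the C12 ester. The sequence after the key step would be about three steps shorter than from 16 (better than the chosen plan). The quaternary centre forms under neutral radical conditions that tolerate the free tertiary alcohol (equal or better in functional-group tolerance).
- Against: A7 has to be made as a single isomer with three stereocentres (the allylic ring carbon C5, C6 and the tertiary C8) by three separate stereocontrolled operations, where the chosen plan needs one. C9 and C10 form under kinetic control, and C9 in A6 is not α to a carbonyl, so it cannot be corrected. The ring-fusion selectivity of a 6-exo closure by a tertiary cyclohexyl radical is not assured. The benzyl-type ether would later have to be removed oxidatively in the presence of the diene.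
- Comparison: on structure the alternative places more of the target into its key-step product. On mechanism it gives up the equilibration at C5, C6 and C9 that the aldol offers. On step economy the saving after the key step should be more than offset by the synthesis of A7.

Key step: step 9

Remark on the chemistry: the R ligand is assigned to the R ketone 4 by analogy with simpler 2-alkyl-2-allylcyclohexanones; should the sense be opposite for this substrate, the S ligand would be used and nothing else changes.

## Route

Step 1
Reactants: 1 2,2,6-trimethylcyclohexan-1-one; 2 allyl chloroformate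
Product: 3 allyl 2,6,6-trimethylcyclohex-1-en-1-yl carbonate
Conditions: LiN(SiMe3)2, THF, 0 °C; then 2, −78 °C → rt
Reagents that add atoms: none
Why: Enolate O-acylation; the ketone has a single α-hydrogen, so only one (tetrasubstituted) enolate can form, and the hard chloroformate should react at oxygen. The stereocentre of 1 is erased.

Step 2
Reactants: 3 allyl 2,6,6-trimethylcyclohex-1-en-1-yl carbonate
Product: 4 (2R)-2-allyl-2,6,6-trimethylcyclohexan-1-one
Conditions: Pd2(dba)3 (2.5 mol %), (R)-t-Bu-PHOX (6.25 mol %), THF, 25 °C
Reagents that add atoms: none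
Why: Decarboxylative asymmetric allylic alkylation (Tsuji allylation): zerovalent palladium ionises the allyl carbonate, CO2 is lost, and the palladium enolate/π-allyl pair recombines inside the chiral phosphinooxazoline pocket. The ligand sets the quaternary C10 as R.

Step 3
Reactants: 4 (2R)-2-allyl-2,6,6-trimethylcyclohexan-1-one
Product: 5 (1R)-1-allyl-1,3,3-trimethyl-2-methylidenecyclohexane
Conditions: Ph3PCH3Br, KOtBu, toluene, 110 °C
Reagents that add atoms: methyltriphenylphosphonium bromide, C[P+](c1ccccc1)(c1ccccc1)c1ccccc1.[Br-]
Why: Wittig methylenation with an alkoxide-generated ylide at high temperature, the conditions used for ketones flanked by two quaternary carbons; the ketone cannot enolise. The new C5=C6 alkene cannot migrate into the ring because both allylic carbons are quaternary.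

Step 4
Reactants: 5 (1R)-1-allyl-1,3,3-trimethyl-2-methylidenecyclohexane
Product: 6 2-[(1R)-1,3,3-trimethyl-2-methylidenecyclohexyl]acetaldehyde
Conditions: K2OsO2(OH)4 (2 mol %), NaIO4, 2,6-lutidine, dioxane/H2O (3:1), rt
Reagents that add atoms: sodium periodate, [Na+].[O-]I(=O)(=O)=O
Why: Lemieux–Johnson cleavage; osmylation should select the open monosubstituted alkene, since the 1,1-disubstituted C5=C6 is shielded on both sides by quaternary carbons. Periodate cleaves the diol in situ to the C8 aldehyde.

Step 5
Reactants: 6 2-[(1R)-1,3,3-trimethyl-2-methylidenecyclohexyl]acetaldehyde; 7 tert-butyl bromoacetate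
Product: 11 tert-butyl 4-oxo-3-[(1R)-1,3,3-trimethyl-2-methylidenecyclohexyl]butanoate (both C9 epimers), via cyclohexylimine 8 (not isolated), via lithium aza-enolate 9 (not isolated), via alkylated imine 10 (not isolated)
Conditions: c-C6H11NH2, MgSO4, Et2O, rt; LiN(iPr)2, THF, −78 → 0 °C; 7, −78 °C → rt; aq. oxalic acid, rt
Reagents that add atoms: water, O
Why: Stork metalloenamine alkylation: the lithiated aldimine is alkylated at C9, its only acidic carbon, by the reactive α-bromo ester, which avoids the self-condensation of a free aldehyde enolate. C9 forms without control, which is acceptable because it later becomes α to the C8 ketone.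

Step 6
Reactants: 11 tert-butyl 4-oxo-3-[(1R)-1,3,3-trimethyl-2-methylidenecyclohexyl]butanoate
Product: 12 tert-butyl 4-hydroxy-3-[(1R)-1,3,3-trimethyl-2-methylidenecyclohexyl]pentanoate (diastereomer mixture)
Conditions: MeMgBr, THF, −78 °C; aq. NH4Cl at −78 °C
Reagents that add atoms: methylmagnesium bromide, C[Mg]Br
Why: Grignard 1,2-addition to the aldehyde, which should be much faster than attack on the hindered tert-butyl ester; this brings in C7. The carbinol centre is oxidised away in step 8, and the cold quench together with the tert-butyl group should keep the γ-hydroxy ester from lactonising.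

Step 7
Reactants: 12 tert-butyl 4-hydroxy-3-[(1R)-1,3,3-trimethyl-2-methylidenecyclohexyl]pentanoate
Product: 14 tert-butyl 4-hydroxy-3-[(1S)-2-(hydroxymethyl)-1,3,3-trimethylcyclohexyl]pentanoate (diastereomer mixture), via alkylborane 13 (not isolated)
Conditions: BH3·THF, THF, 0 °C → rt; NaBO3·4H2O, H2O, rt
Reagents that add atoms: sodium perborate, [Na+].[Na+].O[B-]1(O)OO[B-](O)(O)OO1
Why: Hydroboration–oxidation; boron adds to the open terminal carbon C6 and hydrogen to C5 (anti-Markovnikov), while the tert-butyl ester is reduced far more slowly. C5 forms as a mixture, which the key step tolerates, and the perborate work-up avoids alkaline lactonisation.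

Step 8
Reactants: 14 tert-butyl 4-hydroxy-3-[(1S)-2-(hydroxymethyl)-1,3,3-trimethylcyclohexyl]pentanoate
Product: 15 tert-butyl 3-[(1S)-2-formyl-1,3,3-trimethylcyclohexyl]-4-oxopentanoate (C5 and C9 epimer mixture)
Conditions: Dess–Martin periodinane, CH2Cl2, 0 °C → rt
Reagents that add atoms: none
Why: Dess–Martin oxidation of the primary C6 and the secondary C8 alcohol in one operation under non-basic conditions, so the keto-aldehyde is released without premature aldol chemistry.

Step 9
Reactants: 15 tert-butyl 3-[(1S)-2-formyl-1,3,3-trimethylcyclohexyl]-4-oxopentanoate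
Product: 16 tert-butyl 6α-hydroxy-8-oxo-13,14,15,16,17-pentanorlabdan-12-oate
Conditions: K2CO3 (0.5 equiv), MeOH, 0 °C → rt
Reagents that add atoms: none
Why: Carbonate/methoxide reversibly deprotonates the C7 methyl of the C8 ketone and the enolate adds to the C6 aldehyde, an intramolecular aldol addition of the keto-aldehyde type that forms C6–C7 and ring B. The closure is 6-(enolendo)-exo-trig, because C8 becomes a ring atom; the C9 enolate and the C5 aldehyde enolate could only close four-membered rings, and the C11 ester enolate, which could close a five-membered ring onto C6, is not generated by carbonate. All four diastereomers of 15 are admitted because every centre except C10 is labile: C5 by enolisation of the aldehyde in the open form, C9 by enolisation next to the C8 ketone before and after closure, and C6 by retro-aldol and re-addition. C5 should settle trans to C20 (trans-decalin), since either chair form of a cis-fused aldol keeps a syn-axial clash at the C4 methyls and adds gauche strain. C6 should settle with the hydroxyl α and equatorial, since a 6β-hydroxyl would be syn-axial to both C19 and C20. C9 should settle with the ester arm β and equatorial next to the ketone, so the fixed quaternary C10 governs all three new centres. The step needs addition without condensation; the weak base at or below room temperature and the equatorial C6–O bond of 16, which lies nearly orthogonal to the enolate π system and is badly placed for E1cB loss, should secure this.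

Step 10
Reactants: 16 tert-butyl 6α-hydroxy-8-oxo-13,14,15,16,17-pentanorlabdan-12-oate
Product: 17 tert-butyl 6α-(tert-butyldimethylsilyloxy)-8-oxo-13,14,15,16,17-pentanorlabdan-12-oate
Conditions: TBSOTf, 2,6-lutidine, CH2Cl2, −78 → 0 °C
Reagents that add atoms: tert-butyldimethylsilyl trifluoromethanesulfonate, CC(C)(C)[Si](C)(C)OS(=O)(=O)C(F)(F)F
Why: Silylation of the hindered equatorial hydroxyl with a silyl triflate; the ether blocks retro-aldol in the basic steps that follow. Low temperature and short exposure should spare the tert-butyl ester.

Step 11
Reactants: 17 tert-butyl 6α-(tert-butyldimethylsilyloxy)-8-oxo-13,14,15,16,17-pentanorlabdan-12-oate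
Product: 18 tert-butyl 6α-(tert-butyldimethylsilyloxy)-13,14,15,16-tetranorlabd-8(17)-en-12-oate
Conditions: Ph3PCH3Br, KOtBu, THF, 0 °C → rt
Reagents that add atoms: methyltriphenylphosphonium bromide, C[P+](c1ccccc1)(c1ccccc1)c1ccccc1.[Br-]
Why: Wittig methylenation of the ring ketone brings in C17. C9 is already in its stable equatorial configuration, and the equatorial silyloxy group is a poor, misaligned leaving group for E1cB.

Step 12
Reactants: 18 tert-butyl 6α-(tert-butyldimethylsilyloxy)-13,14,15,16-tetranorlabd-8(17)-en-12-oate
Product: 19 tert-butyl 6α-(tert-butyldimethylsilyloxy)-8α,17-epoxy-13,14,15,16-tetranorlabdan-12-oate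
Conditions: mCPBA, CH2Cl2, 0 °C
Reagents that add atoms: 3-chloroperoxybenzoic acid, O=C(OO)c1cccc(Cl)c1
Why: Prilezhaev epoxidation; the β-face of the exocyclic alkene is screened by the axial C20 methyl, so oxygen should be delivered from the α-face and C17 left β.

Step 13
Reactants: 19 tert-butyl 6α-(tert-butyldimethylsilyloxy)-8α,17-epoxy-13,14,15,16-tetranorlabdan-12-oate
Product: 20 6α-(tert-butyldimethylsilyloxy)-13,14,15,16-tetranorlabdane-8α,12-diol
Conditions: LiAlH4, THF, 0 → 50 °C; Fieser work-up
Reagents that add atoms: none
Why: SN2 opening of the spiro-epoxide by hydride at the primary C17 leaves the oxygen on C8, giving 8α-OH with the 8β-methyl. The same reagent reduces the ester to the C12 alcohol and leaves the silyl ether intact.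

Step 14
Reactants: 20 6α-(tert-butyldimethylsilyloxy)-13,14,15,16-tetranorlabdane-8α,12-diol
Product: 21 6α-(tert-butyldimethylsilyloxy)-8α,12-epoxy-13,14,15,16-tetranorlabdan-12-ol (lactol, both C12 anomers)
Conditions: SO3·pyridine, DMSO, iPr2NEt, CH2Cl2, 0 °C
Reagents that add atoms: none
Why: Parikh–Doering oxidation of the primary alcohol; the tertiary 8-hydroxyl cannot be oxidised and captures the aldehyde as a five-membered lactol. Activated DMSO is much less prone than oxoammonium or ruthenium oxidants to carry a lactol on to the lactone.

Step 15
Reactants: 21 6α-(tert-butyldimethylsilyloxy)-8α,12-epoxy-13,14,15,16-tetranorlabdan-12-ol; 22 2-(triphenylphosphoranylidene)propanal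
Product: 23 (12E)-6α-(tert-butyldimethylsilyloxy)-8α-hydroxy-15-norlabd-12-en-14-al
Conditions: 22, toluene, 100 °C
Reagents that add atoms: none
Why: Wittig olefination of the hydroxy-aldehyde in equilibrium with the lactol; the formyl-stabilised ylide reacts reversibly up to the oxaphosphetane and should give the E-trisubstituted enal, with C11 trans to the formyl group. The neutral medium should keep the tertiary hydroxyl from adding to C12.

Step 16
Reactants: 23 (12E)-6α-(tert-butyldimethylsilyloxy)-8α-hydroxy-15-norlabd-12-en-14-al
Product: 24 (12E)-6α-(tert-butyldimethylsilyloxy)labda-12,14-dien-8α-ol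
Conditions: Ph3PCH3Br, KOtBu, THF, −78 → 0 °C
Reagents that add atoms: methyltriphenylphosphonium bromide, C[P+](c1ccccc1)(c1ccccc1)c1ccccc1.[Br-]
Why: Wittig methylenation of the enal by 1,2-addition completes the diene; the C12=C13 geometry is not touched. Excess ylide at low temperature should outrun conjugate addition of the 8-alkoxide.

Step 17
Reactants: 24 (12E)-6α-(tert-butyldimethylsilyloxy)labda-12,14-dien-8α-ol
Product: 25 (12E)-labda-12,14-diene-6α,8α-diol
Conditions: Bu4NF, THF, rt → 50 °C
Reagents that add atoms: none
Why: Fluoride-induced desilylation; the conditions are non-acidic, so neither the diene nor the tertiary alcohol should be affected.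

Step 18
Reactants: 25 (12E)-labda-12,14-diene-6α,8α-diol; 26 angelic acid
Product: 28 (12E)-8α-hydroxylabda-12,14-dien-6α-yl (2Z)-2-methylbut-2-enoate (target CNP0582767.1), via mixed anhydride 27 (not isolated)
Conditions: 26, 2,4,6-Cl3C6H2COCl, Et3N, toluene, rt; then 25, 80 °C
Reagents that add atoms: none
Why: Yamaguchi esterification through the mixed anhydride; the alcohol attacks the less hindered angeloyl carbonyl, and leaving out a nucleophilic acyl-transfer catalyst avoids the reversible conjugate addition that turns angelates into tiglates. Only the secondary 6α-hydroxyl should react; the tertiary 8-hydroxyl is too hindered.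

## Compound list

1 | 2,2,6-trimethylcyclohexan-1-one (racemic) | CC1CCCC(C)(C)C1=O | starting material
2 | allyl chloroformate | C=CCOC(=O)Cl | starting material
3 | allyl 2,6,6-trimethylcyclohex-1-en-1-yl carbonate | C=CCOC(=O)OC1=C(C)CCCC1(C)C | intermediate
4 | (2R)-2-allyl-2,6,6-trimethylcyclohexan-1-one | C=CC[C@@]1(C)CCCC(C)(C)C1=O | intermediate
5 | (1R)-1-allyl-1,3,3-trimethyl-2-methylidenecyclohexane | C=CC[C@@]1(C)CCCC(C)(C)C1=C | intermediate
6 | 2-[(1R)-1,3,3-trimethyl-2-methylidenecyclohexyl]acetaldehyde | O=CC[C@@]1(C)CCCC(C)(C)C1=C | intermediate
7 | tert-butyl bromoacetate | CC(C)(C)OC(=O)CBr | starting material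
8 | N-cyclohexyl imine of 6 (not isolated) | C1CCCCC1N=CC[C@@]2(C)CCCC(C)(C)C2=C | intermediate
9 | lithium aza-enolate of 8 (not isolated) | [Li]N(C1CCCCC1)C=C[C@@]2(C)CCCC(C)(C)C2=C | intermediate
10 | N-cyclohexyl imine of 11, alkylated at C9 (not isolated) | C1CCCCC1N=CC(CC(=O)OC(C)(C)C)[C@@]2(C)CCCC(C)(C)C2=C | intermediate
11 | tert-butyl 4-oxo-3-[(1R)-1,3,3-trimethyl-2-methylidenecyclohexyl]butanoate (both C9 epimers) | O=CC(CC(=O)OC(C)(C)C)[C@@]1(C)CCCC(C)(C)C1=C | intermediate
12 | tert-butyl 4-hydroxy-3-[(1R)-1,3,3-trimethyl-2-methylidenecyclohexyl]pentanoate (C8 and C9 epimers) | CC(O)C(CC(=O)OC(C)(C)C)[C@@]1(C)CCCC(C)(C)C1=C | intermediate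
13 | alkylborane from 12, drawn as the C6-boryl, O8-boryl adduct (not isolated) | CC(OB)C(CC(=O)OC(C)(C)C)[C@@]1(C)CCCC(C)(C)C1CB | intermediate
14 | tert-butyl 4-hydroxy-3-[(1S)-2-(hydroxymethyl)-1,3,3-trimethylcyclohexyl]pentanoate (C5, C8 and C9 epimers) | CC(O)C(CC(=O)OC(C)(C)C)[C@@]1(C)CCCC(C)(C)C1CO | intermediate
15 | tert-butyl 3-[(1S)-2-formyl-1,3,3-trimethylcyclohexyl]-4-oxopentanoate (C5 and C9 epimers, C10 fixed) | CC(=O)C(CC(=O)OC(C)(C)C)[C@@]1(C)CCCC(C)(C)C1C=O | intermediate
16 | tert-butyl 6α-hydroxy-8-oxo-13,14,15,16,17-pentanorlabdan-12-oate | CC(C)(C)OC(=O)C[C@@H]1[C@@]2(C)CCCC(C)(C)[C@@H]2[C@@H](O)CC1=O | intermediate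
17 | tert-butyl 6α-(tert-butyldimethylsilyloxy)-8-oxo-13,14,15,16,17-pentanorlabdan-12-oate | CC(C)(C)OC(=O)C[C@@H]1[C@@]2(C)CCCC(C)(C)[C@@H]2[C@@H](O[Si](C)(C)C(C)(C)C)CC1=O | intermediate
18 | tert-butyl 6α-(tert-butyldimethylsilyloxy)-13,14,15,16-tetranorlabd-8(17)-en-12-oate | CC(C)(C)OC(=O)C[C@@H]1[C@@]2(C)CCCC(C)(C)[C@@H]2[C@@H](O[Si](C)(C)C(C)(C)C)CC1=C | intermediate
19 | tert-butyl 6α-(tert-butyldimethylsilyloxy)-8α,17-epoxy-13,14,15,16-tetranorlabdan-12-oate | CC(C)(C)OC(=O)C[C@@H]1[C@@]2(C)CCCC(C)(C)[C@@H]2[C@@H](O[Si](C)(C)C(C)(C)C)C[C@@]13OC3 | intermediate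
20 | 6α-(tert-butyldimethylsilyloxy)-13,14,15,16-tetranorlabdane-8α,12-diol | OCC[C@@H]1[C@@]2(C)CCCC(C)(C)[C@@H]2[C@@H](O[Si](C)(C)C(C)(C)C)C[C@@]1(C)O | intermediate
21 | 6α-(tert-butyldimethylsilyloxy)-8α,12-epoxy-13,14,15,16-tetranorlabdan-12-ol (lactol, both C12 anomers) | OC1C[C@@H]2[C@@]3(C)CCCC(C)(C)[C@@H]3[C@@H](O[Si](C)(C)C(C)(C)C)C[C@@]2(C)O1 | intermediate
22 | 2-(triphenylphosphoranylidene)propanal | CC(C=O)=P(c1ccccc1)(c1ccccc1)c1ccccc1 | starting material
23 | (12E)-6α-(tert-butyldimethylsilyloxy)-8α-hydroxy-15-norlabd-12-en-14-al | O=C/C(C)=C/C[C@@H]1[C@@]2(C)CCCC(C)(C)[C@@H]2[C@@H](O[Si](C)(C)C(C)(C)C)C[C@@]1(C)O | intermediate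
24 | (12E)-6α-(tert-butyldimethylsilyloxy)labda-12,14-dien-8α-ol | C=C/C(C)=C/C[C@@H]1[C@@]2(C)CCCC(C)(C)[C@@H]2[C@@H](O[Si](C)(C)C(C)(C)C)C[C@@]1(C)O | intermediate
25 | (12E)-labda-12,14-diene-6α,8α-diol | C=C/C(C)=C/C[C@@H]1[C@@]2(C)CCCC(C)(C)[C@@H]2[C@@H](O)C[C@@]1(C)O | intermediate
26 | angelic acid, (2Z)-2-methylbut-2-enoic acid | C/C=C(/C)C(=O)O | starting material
27 | angelic 2,4,6-trichlorobenzoic anhydride (not isolated) | C/C=C(/C)C(=O)OC(=O)c1c(Cl)cc(Cl)cc1Cl | intermediate
28 | (12E)-8α-hydroxylabda-12,14-dien-6α-yl (2Z)-2-methylbut-2-enoate, CNP0582767.1 | C=C/C(C)=C/C[C@@H]1[C@@]2(C)CCCC(C)(C)[C@@H]2[C@@H](OC(=O)/C(C)=C\C)C[C@@]1(C)O | target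

## Step count and least certain steps

Total: 18 steps. Longest linear sequence: 18 steps; the route is linear, and 2, 7, 22 and 26 are purchased.

**Step 9 (key step).** The most likely failure is incomplete funnelling. The C5 epimer with the formyl group cis to C9 would close to cis-fused aldols, and these can only be corrected by retro-aldol followed by enolisation of a very hindered aldehyde. Conditions strong enough to force that equilibration could also cause E1cB loss of the C6 oxygen. The fallback accepts the dehydration and restores the oxygen afterwards. It sets out from 15: aldol condensation (pyrrolidinium acetate or KOH in methanol, warm) would give tert-butyl 8-oxo-13,14,15,16,17-pentanorlabd-6-en-12-oate F5, in which C5 is epimerisable through the dienolate and C9 through the enolate. Weitz–Scheffer epoxidation (H2O2, NaOH, MeOH, 0 °C), from the α-face because C19 and C20 close the β-face of C6, would give tert-butyl 6α,7α-epoxy-8-oxo-13,14,15,16,17-pentanorlabdan-12-oate F6. Reductive cleavage of the C7–O bond with SmI2 (divalent samarium) in THF/MeOH at −78 °C would return the route at 16.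

**Step 3.** Formation of the oxaphosphetane at a carbonyl flanked by two quaternary carbons may be too slow, and the ylide may decay at the temperature needed. The fallback sets out from 4: addition of MeLi (with anhydrous CeCl3) would give (2R)-2-allyl-1,2,6,6-tetramethylcyclohexan-1-ol F1. Dehydration with SOCl2/pyridine or the Burgess reagent, which can only go toward the new methyl group because both ring neighbours are quaternary, would return the route at 5.

**Step 4.** Discrimination between the two alkenes may be insufficient, so that the exocyclic methylene is also oxidised and the C5 ketone regenerated. The fallback removes the competition by changing the order. It sets out from 4: ozonolysis (O3, CH2Cl2, −78 °C; Me2S) would give 2-[(1R)-1,3,3-trimethyl-2-oxocyclohexyl]acetaldehyde F2. Acetalisation of the aldehyde alone (ethylene glycol, PPTS; the hindered ketone does not react) would give (2R)-2-(1,3-dioxolan-2-ylmethyl)-2,6,6-trimethylcyclohexan-1-one F3. Methylenation as in step 3 would give 2-{[(1R)-1,3,3-trimethyl-2-methylidenecyclohexyl]methyl}-1,3-dioxolane F4, and mild aqueous acid would return the route at 6.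

**Step 15.** The lactol may open too slowly for the weakly nucleophilic ylide. In this step or in the basic step 16 the tertiary 8-oxygen may also add to C12 of the enal and close a cyclic ether. The fallback keeps the 8-oxygen silylated while the diene is built. It sets out from 20: TESOTf/2,6-lutidine would give 6α-(tert-butyldimethylsilyloxy)-8α,12-bis(triethylsilyloxy)-13,14,15,16-tetranorlabdane F7. Swern conditions, which convert a primary triethylsilyl ether directly into the aldehyde, would give 6α-(tert-butyldimethylsilyloxy)-8α-(triethylsilyloxy)-13,14,15,16-tetranorlabdan-12-al F8. Olefination with 22 would give (12E)-6α-(tert-butyldimethylsilyloxy)-8α-(triethylsilyloxy)-15-norlabd-12-en-14-al F9, and methylenation would give (12E)-6α-(tert-butyldimethylsilyloxy)-8α-(triethylsilyloxy)labda-12,14-diene F10. Bu4NF would remove both silyl groups and return the route at 25.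

**Step 18.** Isomerisation of the angeloyl unit to the tigloyl unit may occur during activation or during the slow acyl transfer to the hindered 6α-hydroxyl. The fallback builds the Z-alkene on the ester instead of transferring it. It sets out from 25: carbodiimide coupling with 2-[bis(2,2,2-trifluoroethoxy)phosphoryl]propanoic acid would give (12E)-8α-hydroxylabda-12,14-dien-6α-yl 2-[bis(2,2,2-trifluoroethoxy)phosphoryl]propanoate F11. Still–Gennari olefination with acetaldehyde (KN(SiMe3)2, 18-crown-6, THF, −78 °C) should give the Z-enoate and return the route at 28.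

## Further compounds

F1 | step 3 | (2R)-2-allyl-1,2,6,6-tetramethylcyclohexan-1-ol (C1 epimers) | C=CC[C@@]1(C)CCCC(C)(C)C1(C)O
F2 | step 4 | 2-[(1R)-1,3,3-trimethyl-2-oxocyclohexyl]acetaldehyde | O=CC[C@@]1(C)CCCC(C)(C)C1=O
F3 | step 4 | (2R)-2-(1,3-dioxolan-2-ylmethyl)-2,6,6-trimethylcyclohexan-1-one | O1CCOC1C[C@@]2(C)CCCC(C)(C)C2=O
F4 | step 4 | 2-{[(1R)-1,3,3-trimethyl-2-methylidenecyclohexyl]methyl}-1,3-dioxolane | O1CCOC1C[C@@]2(C)CCCC(C)(C)C2=C
F5 | step 9 | tert-butyl 8-oxo-13,14,15,16,17-pentanorlabd-6-en-12-oate | CC(C)(C)OC(=O)C[C@@H]1[C@@]2(C)CCCC(C)(C)[C@@H]2C=CC1=O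
F6 | step 9 | tert-butyl 6α,7α-epoxy-8-oxo-13,14,15,16,17-pentanorlabdan-12-oate | CC(C)(C)OC(=O)C[C@@H]1[C@@]2(C)CCCC(C)(C)[C@@H]2[C@H]3O[C@H]3C1=O
F7 | step 15 | 6α-(tert-butyldimethylsilyloxy)-8α,12-bis(triethylsilyloxy)-13,14,15,16-tetranorlabdane | CC[Si](CC)(CC)OCC[C@@H]1[C@@]2(C)CCCC(C)(C)[C@@H]2[C@@H](O[Si](C)(C)C(C)(C)C)C[C@@]1(C)O[Si](CC)(CC)CC
F8 | step 15 | 6α-(tert-butyldimethylsilyloxy)-8α-(triethylsilyloxy)-13,14,15,16-tetranorlabdan-12-al | O=CC[C@@H]1[C@@]2(C)CCCC(C)(C)[C@@H]2[C@@H](O[Si](C)(C)C(C)(C)C)C[C@@]1(C)O[Si](CC)(CC)CC
F9 | step 15 | (12E)-6α-(tert-butyldimethylsilyloxy)-8α-(triethylsilyloxy)-15-norlabd-12-en-14-al | O=C/C(C)=C/C[C@@H]1[C@@]2(C)CCCC(C)(C)[C@@H]2[C@@H](O[Si](C)(C)C(C)(C)C)C[C@@]1(C)O[Si](CC)(CC)CC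
F10 | step 15 | (12E)-6α-(tert-butyldimethylsilyloxy)-8α-(triethylsilyloxy)labda-12,14-diene | C=C/C(C)=C/C[C@@H]1[C@@]2(C)CCCC(C)(C)[C@@H]2[C@@H](O[Si](C)(C)C(C)(C)C)C[C@@]1(C)O[Si](CC)(CC)CC
F11 | step 18 | (12E)-8α-hydroxylabda-12,14-dien-6α-yl 2-[bis(2,2,2-trifluoroethoxy)phosphoryl]propanoate | C=C/C(C)=C/C[C@@H]1[C@@]2(C)CCCC(C)(C)[C@@H]2[C@@H](OC(=O)C(C)P(=O)(OCC(F)(F)F)OCC(F)(F)F)C[C@@]1(C)O
A1 | alternative 1 | 6-(triisopropylsilyloxy)drim-6-en-11-al (5α-H, 8β-methyl, 9β-formyl, 10β-methyl) | O=C[C@@H]1[C@@]2(C)CCCC(C)(C)[C@@H]2C(O[Si](C(C)C)(C(C)C)C(C)C)=C[C@@H]1C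
A2 | alternative 1 | (2E,8Z,10E)-3,7,7-trimethyl-9-(triisopropylsilyloxy)dodeca-2,8,10-trienal | O=C/C=C(\C)CCCC(C)(C)/C=C(O[Si](C(C)C)(C(C)C)C(C)C)/C=C/C
A3 | alternative 2 | ethyl 3-(tert-butyldimethylsilyloxy)-5-(dimethylamino)-6-formyl-6-methylcyclohex-3-ene-1-carboxylate | CCOC(=O)[C@H]1CC(O[Si](C)(C)C(C)(C)C)=C[C@H](N(C)C)[C@]1(C)C=O
A4 | alternative 2 | ethyl (2E)-3-methyl-4-oxobut-2-enoate | CCOC(=O)/C=C(\C)C=O
A5 | alternative 2 | (1E)-3-(tert-butyldimethylsilyloxy)-N,N-dimethylbuta-1,3-dien-1-amine | CN(C)/C=C/C(=C)O[Si](C)(C)C(C)(C)C
A6 | alternative 3 | methyl 8α-hydroxy-6α-(4-methoxybenzyloxy)-13,14,15,16-tetranorlabdan-12-oate | COC(=O)C[C@@H]1[C@@]2(C)CCCC(C)(C)[C@@H]2[C@@H](OCc3ccc(OC)cc3)C[C@@]1(C)O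
A7 | alternative 3 | methyl (2E)-4-hydroxy-6-(4-methoxybenzyloxy)-4-methyl-6-(2,6,6-trimethylcyclohex-2-en-1-yl)hex-2-enoate, C5, C6 and C8 (labdane numbering) as in A6 | COC(=O)/C=C/[C@](C)(O)C[C@H](OCc1ccc(OC)cc1)[C@@H]1C(C)=CCCC1(C)C
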